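(The runs were computed for substances that don't exist; scatter was added.)

I began from a one-step, first-order world, in which the share of the charge turned into target at a given time does not depend on the charge, and the readings refused it: at 18 min the larch flask stood at 38.6% of its charge, the ash flask at 27.6%, the alder flask at 22.5%.

| flask | starting material | time |
|---|---|---|
| ash | 1.00 M |  |
| larch | 0.500 M |  |
| alder | 1.50 M |  |
| maple | 2.10 M | 18 min |

| run | time / min | [target] / M |
|---|---|---|
| ash run | 0.72 | 0.030 |
| ash run | 1.4 | 0.084 |
| ash run | 2.6 | 0.125 |
| ash run | 5.0 | 0.218 |
| ash run | 9.5 | 0.265 |
| ash run | 18 | 0.276 |
| larch run | 0.72 | 0.017 |
| larch run | 1.4 | 0.028 |
| larch run | 2.6 | 0.107 |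
| larch run | 5.0 | 0.131 |
| larch run | 9.5 | 0.183 |
| larch run | 18 | 0.193 |
| alder run | 0.72 | 0.025 |
| alder run | 1.4 | 0.111 |
| alder run | 2.6 | 0.176 |
| alder run | 5.0 | 0.247 |
| alder run | 9.5 | 0.311 |
| alder run | 18 | 0.337 |

(standard deviation of a reading: 0.01 M)

- apparent order in [starting material] of the starting rate, round the charge of the ash run (the rate where two percent of its starting material have turned into target) (one fixed amount of target, the same in the runs compared)
- target in the maple run at 18 min, as a share of the starting material charged
- which of these the readings show (the product speeds the reaction / two substrates go astray together / the product decays)

- Overall: starting material -> target.
- Constant volume, constant temperature.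
- An order is taken over about fifteen percent of the charge, up and down.

So I let a second route compete, one in which two molecules of starting material pair, and named B the break-even concentration, the [starting material] at which pairing and the one-step route spend starting material equally, which makes the one-step share at any moment, the selectivity, B/(B + [starting material]). I first replaced the falling [starting material] by its mean, half the charge. Taking the last reading as the end of the fall, although the alder flask still went from 0.311 M at 9.5 min to 0.337 M at 18 min, that gave B = 0.217 M from the alder flask and a maple share of 17.1%. The check on that step failed, since the larch flask gave 0.157 M, less than the alder value, where a constant should not move.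

The mean was the weak link, so I summed the share over the whole fall instead: target made = B ln((B + charge)/B). The difference between the larch and alder flasks, solved in two passes, gave the break-even concentration 0.131 M and then 0.152 M. The ash flask, unused so far, was predicted at 0.279 M against its reading of 0.276 M. Stepping up from the alder reading, I committed to 18.3% for the maple flask.

The forecast gave an order of 0.6 (0.2 to 1.1), a maple share of 18% (16.5% to 19.5%) and "two substrates go astray together", reasoning that “this points to a loss second order in substrate”.

The maple flask gave 18.5% of its charge as target at 18 min, the apparent order round the charge of the ash flask came out at 0.55, and what the readings show is that two substrates go astray together.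

    starting material → intermediate (0.1704 /min)
    intermediate → target (1.092 /min)
    2 starting material → homo dimer (0.5892 /M/min)

Taking the passing of two starting material into homo dimer out of these steps moves the readings by 41 times their scatter, root mean square. With B at 0.152 M, the alder flask at its start sends about 9.18% of the starting material it spends towards the intermediate, and the maple flask at its start about 6.73%.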